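Readings and results were computed for an exercise, and the scatter is random.

In this closed, stirred vessel the free monomer goes into chains and into what the readings do not list, which appears as a shortfall in the balance. That shortfall is what to watch.

| flask | free monomer | initiator | temperature | remark | time |
|---|---|---|---|---|---|
| alder | 0.52 M | 2.5 mol% | 78 °C | run made earlier |  |
| larch | 0.52 M | 3.8 mol% | 105 °C | run made earlier |  |
| birch | 0.78 M | 5 mol% | 78 °C | run made earlier |  |
| Thursday's | 0.52 M | 5 mol% | 90 °C |  | 20 min |
| Wednesday's | 0.52 M | 5 mol% | 65 °C |  | 20 min |
| Friday's | 0.52 M | 5 mol% | 115 °C |  | 20 min |

- alder (time / min: monomer in chains / %, free monomer / %): 2.50: 0.2, 95.3; 8.00: 12.4, 78.4; 15.0: 34.8, 53.1; 40.0: 65.8, 9.2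
- larch (time / min: monomer in chains / %, free monomer / %): 2.50: 22.1, 59.6; 5.00: 43.3, 25.8; 8.00: 52.5, 7.8; 10.0: 57.9, 3.1
- birch (time / min: monomer in chains / %, free monomer / %): 2.50: 10.7, 90.8; 8.00: 45.4, 48.9; 15.0: 71.1, 16.1; 40.0: 85.0, 1.0

(standard deviation of a reading: 1 percentage point)

- the analysis behind the earlier runs scatters by 1 percentage point, standard deviation

* the flask with the highest amount of monomer in chains, in percent of the free monomer charged ("all alike" if they lie within 1.5 percentage points) (Thursday's / Wednesday's / Friday's / all alike)
* final monomer in chains, as a percentage of the free monomer charged, in Thursday's
* final monomer in chains, as a percentage of the free monomer charged, in Wednesday's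
* final monomer in chains, as a percentage of the free monomer charged, in Friday's

We reckon with the rates. Over a run, the rate into chains against the rate of other loss gives chains made per unit of shortfall, which we call the branch ratio (a selectivity factor). Alder and larch share one monomer charge. The last readings give 2.63 for alder and 1.48 for larch. We take the ratio as proportional to the initiator loading, and once that is divided out, the heat from alder to larch costs a factor 2.69, read with the scatter of the readings.

Carried from larch to Friday's, the loading raises the ratio by 1.32 and the heat lowers it by 1.44. That gives Friday's a branch ratio of 1.35, so 57.4% of the reacted monomer should stand in chains.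

Turnovers, the natural logarithm of the fall in free monomer, tell whether the ratio applies. Larch made 3.47 by 10.0 min, and Friday's is hotter and runs longer, so we expect it to finish. Thursday's ratio comes to 3.39, higher than Friday's, so we put Thursday's first. Wednesday's, colder than alder, we expect to stop on turnovers rather than on the ratio.

The forecast names Thursday's, with 72% there, 43% in Wednesday's and 50% in Friday's, below our share, saying of Friday's that “the side loss takes about half”.

The flasks give Thursday's as highest, with 73.4% in Thursday's, 35.4% in Wednesday's, where 60% of the free monomer remains, and 55.3% in Friday's.

    free monomer + initiator → living end + monomer in chains (k = 0.270 /M/min, Ea = 59.0 kJ/mol)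
    free monomer + living end → monomer in chains + living end, rate k2*[living end]*[free monomer] (k = 11.0 /M/min, Ea = 48.0 kJ/mol)
    free monomer + monomer in chains → side product (k = 0.0310 /M/min, Ea = 73.0 kJ/mol)
    free monomer → uncatalysed product (k = 0.0250 /min, Ea = 97.0 kJ/mol)
    (constants at 90 °C)

Friday's ends with 0% free monomer, so its branch ratio stands at 1.24, against our 1.35. The main reason for its shortfall is the step from free monomer to uncatalysed product: without that step, Friday's reaches 86.8%. In the scheme, chain growth over that step goes with [living end] at one temperature. A neighbour of Friday's with 12 mol% of initiator ends with 0.0297 M of living end against 0.0161 M in Friday's, and scaling our ratio by these end values gives 2.50, a share of 71.4%; that neighbour gives 69.0%.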